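The rate constants were chosen freely; the result is computed.

If L was to lead at the end, it had to pass D before the time ran out, so I looked for that crossing in two flasks that differ in time.

| setting | elm | ash |
|---|---|---|
| X | 31 mM | 31 mM |
| G | 0.33 mol% | 0.33 mol% |
| time | 2.5 d | 4.0 d |

    X → D (k1 = 0.32 /h)
    G + D → G + L (k2 = 140 /M/h)
    X → Z (k3 = 0.022 /h)

- which of these there is most of at the end, counted by the X in it, elm (Z / L / X / D)
- which of these there is most of at the end, counted by the X in it, ash (Z / L / X / D)
- the largest of these amounts at the end, in percent of the X charged, elm
- the largest of these amounts at the end, in percent of the X charged, ash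

I began with X, which left for D and Z together at 0.342 /h, so D received 93.6 % of it and Z the other 6.40 %. G comes back unchanged from its step, so D met a steady [G] of 0.102 mM and fell pseudo-first-order at 0.0143 /h. That is far slower than the loss of X, which made it the rate-limiting step, and it gave D a half-life of 2.02 d.

Taking X as gone at once, I had L at 53.9 % in elm and 69.9 % in ash. That was the weak link, since X takes on average 2.92 h to leave, so I started the fall of D that much later. The crossing time, the time from the start at which [L] comes to equal [D], is this delay plus one half-life of D: 2.14 d. It lay before the end of either flask. I committed to L at 52.3 % for elm, and L at 68.9 % for ash.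

The forecast put L first in elm at 52.2 % and L first in ash at 68.9 %, “leaving L as the largest amount at both times”.

The run ended elm with L at 52.2 % and D at 41.4 %, and ash with L at 68.9 % and D at 24.7 %. In ash, X turned into D early, half of that turnover being done by 0.0846 d, and X stood at 0 % at 2.00 d. In ash, the turning of D into L by G had 28 % of its turnover up to the end behind it at 0.800 d, and at 2.00 d, short of my crossing at 2.14 d, D at 49.1 % still led L at 44.5 %. For the neighbour of ash with 0.13 mol% of G, the crossing time comes to 5.24 d, later than its end at 4.0 d. That flask ended with D largest, at 55.4 % against L at 38.2 %.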